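Start from a ratio: the part not yet product at one late reading over the part at the next. Here is what is asked and what is known.

| flask | substrate | temperature | remark | time |
|---|---|---|---|---|
| Monday's | 1 M | 11 °C | run made earlier |  |
| Sunday's | 1 M | 25 °C | run made earlier |  |
| delta | 2.0 M | 30 °C |  | 10 h |
| eta | 2.0 M | 5 °C |  | 10 h |

| run | time / h | product / % | substrate / % |
|---|---|---|---|
| Monday's | 5.00 | 8.2 | 19.9 |
| Monday's | 10.0 | 22.0 | 10.4 |
| Monday's | 15.0 | 37.3 | 5.5 |
| Monday's | 20.0 | 50.1 | 2.7 |
| Sunday's | 2.00 | 11.5 | 11.6 |
| Sunday's | 4.00 | 29.1 | 3.3 |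
| Sunday's | 6.00 | 45.5 | 1.7 |
| Sunday's | 8.00 | 59.3 | 0.5 |

(scatter of a reading: 0.3 percentage points)

- steps thought possible: substrate -> intermediate A; intermediate A <-> intermediate B; intermediate B -> product; substrate <-> dormant form

* the flask with the highest amount of product, in percent of the substrate charged ("all alike" if they lie within 1.5 percentage points) (delta / eta / all alike)
* final product, as a percentage of the substrate charged, in delta
* final product, as a percentage of the substrate charged, in eta

On Sunday's run the part left goes from 54.5% to 40.7% between 6.00 h and 8.00 h. That gives 0.146 h⁻¹. This logarithm of the ratio per hour is the tail rate, an apparent first-order constant. Monday's last two readings give 0.0457 h⁻¹, so going from 11 °C to 25 °C multiplies the tail rate by 3.20.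

I assume the same factor per degree holds, and that percentages carry from 1 M to 2.0 M, which is untested. Delta's clock then runs 1.51 times Sunday's. Its 10 h equal 15.1 h of Sunday's time, and by my reckoning the tail leaves 14.3%.

The weak link is that factor, built from the last two readings of each run. Reforge it from the curves. Monday's last product, 50.1%, falls on Sunday's curve at 6.67 h, so the factor becomes 3.00. Delta's clock becomes 1.48 times Sunday's, the part left 15.1%, and I commit to 84.9% product. Eta's clock is 0.208 times Sunday's, so its 10 h equal 2.08 h. I take Sunday's 11.5% at 2.00 h for eta, which is less than my delta figure.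

The forecast says delta, with 86% in delta and 11% in eta, noting that “The product curves overlay if Monday's time is divided by about 3”. Its delta figure stands above mine.

    substrate → intermediate A (k = 0.140 h⁻¹, Ea = 81.0 kJ mol⁻¹)
    intermediate A ⇌ intermediate B (K = 1.70, k = 1.20 h⁻¹, Ea = 78.0 kJ mol⁻¹, ΔH = −56.0 kJ mol⁻¹)
    intermediate B → product (k = 0.0540 h⁻¹, Ea = 82.0 kJ mol⁻¹)
    substrate ⇌ dormant form (K = 0.890, k = 0.270 h⁻¹, Ea = 97.0 kJ mol⁻¹, ΔH = 16.0 kJ mol⁻¹)
    (constants at 5 °C)

Delta gives 80.8% and eta 9.36%, so delta holds more. At 10.0 h, delta's part left stands as intermediate A 15.6%, intermediate B 3.57% and dormant form 0.00923%, with substrate at 0%. From 5.00 h on, delta's part left falls at 0.186 h⁻¹, slower than the 0.216 h⁻¹ of the tail rate carried to 30 °C.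

Now read eta on to 25 h. The tail rate carried to 5 °C is 0.0304 h⁻¹, which from eta's 90.6% left gives 42.6% product. Eta at that time gives 33.9%, less than that.

All runs come from a simulation from invented constants.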